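The leftover solid came first: in Saturday's flask 59.5% of the E charged still stood at 120 s, and from 25.0 s on the E readings fell on a straight line.

- Saturday's: E 1.5 M; the very flask that is asked about, followed so far
- flask: E 1.5 M; time 4.0 min

Saturday's run (percent of the E charged)

| time / s | G / % | E / % |
|---|---|---|
| 10.0 | 0.8 | 95.8 |
| 15.0 | 0.2 | 94.6 |
| 25.0 | 3.3 | 91.1 |
| 40.0 | 5.3 | 86.0 |
| 80.0 | 15.5 | 72.7 |
| 120 | 26.8 | 59.5 |

(standard deviation of a reading: 0.5 percentage points)

- given per volume of solution although it is solid: E
- at the start none of E is in solution

- amount of G in percent of the E charged, at 50 s, 2.0 min and 4.0 min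

I read that line as a zero-order feed of E into solution. Its slope between 25.0 s and 120 s gave θ = 5.01 min, the time in which the whole charge would go at that slope, which I call the emptying time. The asked 4.0 min is shorter than θ, so I let the line run on, and it put 79.8% of the E gone by then.

G lagged behind that loss. The gap, E lost minus G, read 8.70%, 11.8% and 13.7% at 40.0 s, 80.0 s and 120 s. I took two extreme flasks. If the gap stopped growing at its last reading, G at 4.0 min would be 66.1%. If it kept its share of the E lost, G would be 52.8%. The gap grew less in the second interval than in the first, yet it still grew, so I placed the flask between them and committed to the midpoint, 59.5%. At 50 s I interpolated 7.85%, and at 2.0 min I kept the reading, 26.8%.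

The forecast gave 7.6%, 26.7% and 63%, the last higher than mine, with the caution that “the solid may run out before then”.

The flask gave 8.14%, 26.7% and 58.9% of G, with J the dissolved E:

    J → G (k = 0.0310 s⁻¹)
    2 J → L (k = 0.0200 M⁻¹ s⁻¹)
    J + L → Z (k = 0.0620 M⁻¹ s⁻¹)
    2 J → D (k = 3.70 × 10⁻⁶ M⁻¹ s⁻¹)
    E ⇌ J, rate k5*(cs5 - [J]) while solid is left; crystals form when [J] > cs5 (solubility = 1.30 M, k = 0.00420 s⁻¹)

At 4.00 min the flask held 20.6% of E, and θ had promised 20.2%. For a flask with twice the E, taking the feed in M per unit time as unchanged, I reckoned θ at 10.0 min and, in proportion, 29.4% of G from this flask's 58.9%. The run with twice the E held 29.4%.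

The runs were generated by integration from invented constants.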